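Ring C of the flavanone is disconnected at C3–C4 and O1–C2. This reveals a ring A salicylaldehyde, whose formyl carbon (C4) sits ortho to the phenol oxygen O1, and a ring B arylacetylene carrying C2 and C3. In the key step a rhodium acyl hydride, held by the O1 phenoxide, adds across the alkyne to forge C3–C4 as an (E)-2'-hydroxychalcone; a chiral cinchona thiourea then closes ring C in the same flask by 6-endo oxa-Michael addition of O1 to C2 and sets the only stereocentre. The step exploits the ortho O1/C4 pair and the twofold symmetry of the phloroglucinol ring A, whose two ortho oxygens are equivalent.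

Key step: step 6

Remark: the sense of induction of cinchona thioureas on this chalcone class is assigned by analogy; the route is written with the quinidine-derived catalyst, and the quinine-derived pseudoenantiomer is the direct replacement if the opposite face of C2 is favoured.

Step 1
Reactants: 1 2-bromo-4,5-dihydroxybenzaldehyde
Product: 2 2-bromo-5-hydroxy-4-[(2-methylbut-3-yn-2-yl)oxy]benzaldehyde
Conditions: HC≡CC(CH3)2Cl (1.2 equiv), K2CO3 (1.05 equiv), KI (cat.), CuI (cat.), acetone, 56 °C, Ar
Reagents that add atoms: 3-chloro-3-methylbut-1-yne, C#CC(C)(C)Cl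
Why: Williamson-type O-alkylation (copper-assisted propargylic substitution): one equivalent of weak base ionises only the 4-OH, which is para to the formyl group and the more acidic of the two, so the tertiary propargyl group should go to that oxygen.

Step 2
Reactants: 2 2-bromo-5-hydroxy-4-[(2-methylbut-3-yn-2-yl)oxy]benzaldehyde
Product: 3 5-bromo-8-hydroxy-2,2-dimethyl-2H-chromene-6-carbaldehyde
Conditions: o-xylene, 145 °C
Reagents that add atoms: none
Why: Aromatic propargyl Claisen rearrangement to the only free ortho carbon (between C–Br and C–O), followed by enolisation, 1,5-hydrogen shift and 6π oxa-electrocyclisation, is the standard thermal cascade to 2,2-dimethyl-2H-chromenes; no stereocentre is formed.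

Step 3
Reactants: 3 5-bromo-8-hydroxy-2,2-dimethyl-2H-chromene-6-carbaldehyde
Product: 4 8-hydroxy-2,2-dimethyl-5-(3-methylbut-2-en-1-yl)-2H-chromene-6-carbaldehyde
Conditions: Bu3SnCH2CH=C(CH3)2 (1.3 equiv), Pd(PPh3)4 (5 mol%), DMF, 100 °C
Reagents that add atoms: tributyl(3-methylbut-2-en-1-yl)stannane, CCCC[Sn](CCCC)(CCCC)CC=C(C)C
Why: Stille coupling: the C–Br bond is activated towards zerovalent palladium by the ortho formyl group, and reductive elimination at the unsubstituted allyl terminus should be favoured because a 1,1-dimethylallyl group cannot be placed between two ortho substituents, so the linear prenyl isomer is expected.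

Step 4
Reactants: 4 8-hydroxy-2,2-dimethyl-5-(3-methylbut-2-en-1-yl)-2H-chromene-6-carbaldehyde
Product: 5 6-ethynyl-2,2-dimethyl-5-(3-methylbut-2-en-1-yl)-2H-chromen-8-ol
Conditions: dimethyl (1-diazo-2-oxopropyl)phosphonate (1.3 equiv), K2CO3, MeOH, 0 °C to rt
Reagents that add atoms: dimethyl (1-diazo-2-oxopropyl)phosphonate, COP(=O)(OC)C(=[N+]=[N-])C(C)=O
Why: Seyferth–Gilbert homologation in its Ohira–Bestmann form converts the aryl aldehyde into the terminal alkyne under mild carbonate conditions that the chromene, the prenyl group and the free phenol should tolerate.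

Step 5
Reactants: 6 2,4,6-trihydroxybenzaldehyde
Product: 7 2,4-bis[(tert-butyldimethylsilyl)oxy]-6-hydroxybenzaldehyde
Conditions: TBSCl (2.05 equiv), imidazole, CH2Cl2, 0 °C
Reagents that add atoms: tert-butyldimethylsilyl chloride, CC(C)(C)[Si](C)(C)Cl
Why: Selective silylation: the two ortho hydroxyls of 6 are equivalent, and once the para and one ortho oxygen carry silicon the last hydroxyl is tied up in the hydrogen bond to the formyl oxygen and should stay free.

Step 6
Reactants: 5 6-ethynyl-2,2-dimethyl-5-(3-methylbut-2-en-1-yl)-2H-chromen-8-ol; 7 2,4-bis[(tert-butyldimethylsilyl)oxy]-6-hydroxybenzaldehyde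
Product: 9 (2S)-5,7-bis[(tert-butyldimethylsilyl)oxy]-2-[8-hydroxy-2,2-dimethyl-5-(3-methylbut-2-en-1-yl)-2H-chromen-6-yl]-2,3-dihydro-4H-chromen-4-one, via 2'-hydroxychalcone 8 (not isolated)
Conditions: [RhCl(cod)]2 (2.5 mol%), Fe(C5H4PPh2)2 (5 mol%), Na2CO3 (5 mol%), PhMe, 80 °C; then 9-amino-9-deoxy-epi-quinidine 3,5-bis(trifluoromethyl)phenyl thiourea (20 mol%), PhMe, 0 °C
Reagents that add atoms: none
Why: Oxidative addition of the formyl C–H bond of 7 to monovalent rhodium, assisted by chelation of the ortho phenoxide, gives an acyl rhodium hydride; syn-hydrometalation of the alkyne of 5 with rhodium at the terminal carbon and C–C reductive elimination forge C3–C4 and release (E)-chalcone 8, which the bifunctional cinchona thiourea then cyclises by conjugate addition of O1 to C2. The closest known reactions are the chelation-assisted rhodium-catalysed hydroacylation of alkynes with salicylaldehydes run in tandem with oxa-Michael addition, and the cinchona-base-catalysed asymmetric cyclisation of 2'-hydroxychalcones to flavanones. Ring C closes in the 6-endo-trig mode. The C2 stereocentre is set by the catalyst alone: the quinuclidine nitrogen activates the 2'-OH while the thiourea binds the enone carbonyl, so that O1 should be delivered to one enantiotopic face of C2 to give the (2S) configuration. The step needs linear regioselectivity in the hydroacylation, secured by the ortho prenyl group that keeps rhodium off the internal alkyne carbon, chemoselectivity for the alkyne over the chromene and prenyl alkenes, which are inert to this catalyst, and a slow uncatalysed ring closure, secured by the silyl group on the second ortho oxygen and the low temperature.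

Step 7
Reactants: 9 (2S)-5,7-bis[(tert-butyldimethylsilyl)oxy]-2-[8-hydroxy-2,2-dimethyl-5-(3-methylbut-2-en-1-yl)-2H-chromen-6-yl]-2,3-dihydro-4H-chromen-4-one
Product: 10 (2S)-5,7-dihydroxy-2-[8-hydroxy-2,2-dimethyl-5-(3-methylbut-2-en-1-yl)-2H-chromen-6-yl]-2,3-dihydro-4H-chromen-4-one (CNP0224359.1)
Conditions: KHF2 (6 equiv), MeOH, rt
Reagents that add atoms: none
Why: Fluoride-mediated cleavage of the two aryl silyl ethers under weakly acidic, base-free conditions, so that retro-oxa-Michael opening of ring C is avoided and the C2 configuration should be kept.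

Compound list

1 | 2-bromo-4,5-dihydroxybenzaldehyde | O=Cc1cc(O)c(O)cc1Br | starting material
2 | 2-bromo-5-hydroxy-4-[(2-methylbut-3-yn-2-yl)oxy]benzaldehyde | O=Cc1cc(O)c(OC(C)(C)C#C)cc1Br | intermediate
3 | 5-bromo-8-hydroxy-2,2-dimethyl-2H-chromene-6-carbaldehyde | O=Cc1cc(O)c2OC(C)(C)C=Cc2c1Br | intermediate
4 | 8-hydroxy-2,2-dimethyl-5-(3-methylbut-2-en-1-yl)-2H-chromene-6-carbaldehyde | O=Cc1cc(O)c2OC(C)(C)C=Cc2c1CC=C(C)C | intermediate
5 | 6-ethynyl-2,2-dimethyl-5-(3-methylbut-2-en-1-yl)-2H-chromen-8-ol | C#Cc1cc(O)c2OC(C)(C)C=Cc2c1CC=C(C)C | intermediate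
6 | 2,4,6-trihydroxybenzaldehyde | O=Cc1c(O)cc(O)cc1O | starting material
7 | 2,4-bis[(tert-butyldimethylsilyl)oxy]-6-hydroxybenzaldehyde | O=Cc1c(O)cc(O[Si](C)(C)C(C)(C)C)cc1O[Si](C)(C)C(C)(C)C | intermediate
8 | (E)-1-{2,4-bis[(tert-butyldimethylsilyl)oxy]-6-hydroxyphenyl}-3-[8-hydroxy-2,2-dimethyl-5-(3-methylbut-2-en-1-yl)-2H-chromen-6-yl]prop-2-en-1-one | CC(C)=CCc1c(/C=C/C(=O)c2c(O)cc(O[Si](C)(C)C(C)(C)C)cc2O[Si](C)(C)C(C)(C)C)cc(O)c2OC(C)(C)C=Cc12 | intermediate
9 | (2S)-5,7-bis[(tert-butyldimethylsilyl)oxy]-2-[8-hydroxy-2,2-dimethyl-5-(3-methylbut-2-en-1-yl)-2H-chromen-6-yl]-2,3-dihydro-4H-chromen-4-one | CC(C)=CCc1c([C@@H]2CC(=O)c3c(O[Si](C)(C)C(C)(C)C)cc(O[Si](C)(C)C(C)(C)C)cc3O2)cc(O)c2c1C=CC(C)(C)O2 | intermediate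
10 | (2S)-5,7-dihydroxy-2-[8-hydroxy-2,2-dimethyl-5-(3-methylbut-2-en-1-yl)-2H-chromen-6-yl]-2,3-dihydro-4H-chromen-4-one (CNP0224359.1) | CC(C)=CCc1c([C@@H]2CC(=O)c3c(O)cc(O)cc3O2)cc(O)c2c1C=CC(C)(C)O2 | target

Total step count: 7. Longest linear sequence: 6 steps (steps 1, 2, 3, 4, 6 and 7); step 5 prepares the second fragment.

Steps most likely to fail

Step 6. The catalysed ring closure may proceed with poor facial selectivity, because conjugate addition to this electron-rich, ortho-substituted β-aryl enone is slow and reversible ring opening can erode the enantiomeric excess. The fallback sets out from chalcone 8, generated as in step 6 but without the chiral catalyst. It is closed with DBU (10 mol%) in PhMe at rt to the racemic 5,7-bis(silyloxy)flavanone F1. Kinetic resolution by asymmetric transfer hydrogenation with RhCl(C5Me5)[(R,R)-TsNCHPhCHPhNH2] (1 mol%), HCO2H/Et3N, EtOAc, rt, stopped near half conversion, should reduce the (2R)-ketone to the cis-(2R,4R)-flavan-4-ol F2. The untouched (2S)-ketone is separated by chromatography, and the route is rejoined at 9.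

Step 3. Carbon–carbon bond formation may occur at the substituted allyl terminus (reverse prenyl isomer), or transmetalation at the doubly flanked C–Br bond may stall. The fallback sets out from 3. Stille allylation with allyltributylstannane (Pd(PPh3)4, DMF, 90 °C), for which no regiochemical question arises, should give 5-allyl-8-hydroxy-2,2-dimethyl-2H-chromene-6-carbaldehyde F3. Olefin cross-metathesis with 2-methylbut-2-ene (second-generation Grubbs catalyst RuCl2(=CHPh)(PCy3)(H2IMes), CH2Cl2, 40 °C) then installs the prenyl terminus, and the route is rejoined at 4.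

Step 1. Alkylation may take place at the wrong catechol oxygen or at both. The fallback sets out from 1 and reverses the order of differentiation:
- The dianion (NaH, 2.2 equiv, DMF, 0 °C) is treated with MOMCl (1.0 equiv). The 5-oxide, which is not conjugated to the formyl group, is the more nucleophilic, so 2-bromo-4-hydroxy-5-(methoxymethoxy)benzaldehyde F4 should result.
- The only free hydroxyl is then alkylated with 3-chloro-3-methylbut-1-yne (K2CO3, KI, CuI, acetone, 56 °C) to give 2-bromo-5-(methoxymethoxy)-4-[(2-methylbut-3-yn-2-yl)oxy]benzaldehyde F5.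
- Thermal rearrangement (o-xylene, 145 °C) gives 5-bromo-8-(methoxymethoxy)-2,2-dimethyl-2H-chromene-6-carbaldehyde F6.
- Acetal cleavage (HCl, MeOH, 40 °C) rejoins the route at 3.

Further compounds

F1 | step 6 | racemic 5,7-bis[(tert-butyldimethylsilyl)oxy]-2-[8-hydroxy-2,2-dimethyl-5-(3-methylbut-2-en-1-yl)-2H-chromen-6-yl]-2,3-dihydro-4H-chromen-4-one | CC(C)=CCc1c(C2CC(=O)c3c(O[Si](C)(C)C(C)(C)C)cc(O[Si](C)(C)C(C)(C)C)cc3O2)cc(O)c2c1C=CC(C)(C)O2
F2 | step 6 | (2R,4R)-5,7-bis[(tert-butyldimethylsilyl)oxy]-2-[8-hydroxy-2,2-dimethyl-5-(3-methylbut-2-en-1-yl)-2H-chromen-6-yl]-3,4-dihydro-2H-chromen-4-ol | CC(C)=CCc1c([C@H]2C[C@@H](O)c3c(O[Si](C)(C)C(C)(C)C)cc(O[Si](C)(C)C(C)(C)C)cc3O2)cc(O)c2c1C=CC(C)(C)O2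
F3 | step 3 | 5-allyl-8-hydroxy-2,2-dimethyl-2H-chromene-6-carbaldehyde | O=Cc1cc(O)c2OC(C)(C)C=Cc2c1CC=C
F4 | step 1 | 2-bromo-4-hydroxy-5-(methoxymethoxy)benzaldehyde | O=Cc1cc(OCOC)c(O)cc1Br
F5 | step 1 | 2-bromo-5-(methoxymethoxy)-4-[(2-methylbut-3-yn-2-yl)oxy]benzaldehyde | O=Cc1cc(OCOC)c(OC(C)(C)C#C)cc1Br
F6 | step 1 | 5-bromo-8-(methoxymethoxy)-2,2-dimethyl-2H-chromene-6-carbaldehyde | O=Cc1cc(OCOC)c2OC(C)(C)C=Cc2c1Br
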